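The data were generated by integration on assumed constants; the scatter is artificial.

Two questions stand, and both concern the noon flask, so far followed to 50.0 h.

| setting | noon | dusk | flask |
|---|---|---|---|
| E | 0.20 M | 0.40 M | 0.20 M |
| Q | 8.9 mM (held) | 8.9 mM (held) | 8.9 mM (held) |
| remark | the very flask that is asked about, followed so far | run made earlier |  |
| time |  |  | 4.0 d |

noon run (percent of the E charged)

| time / h | G / % | E / % |
|---|---|---|
| 4.00 | 2 | 97 |
| 12.0 | 10 | 91 |
| 20.0 | 16 | 82 |
| 30.0 | 21 | 72 |
| 50.0 | 37 | 55 |

dusk run (percent of the E charged)

| time / d | G / % | E / % |
|---|---|---|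
| 0.833 | 4 | 88 |
| 1.67 | 15 | 82 |
| 2.50 | 22 | 74 |
| 3.00 | 27 | 68 |
| 4.00 | 38 | 58 |

(scatter of a reading: 1.5 percentage points)

- how much G there is at 4.0 d, in percent of the E charged
- concentration of D in solution at 4.0 d, in percent of saturation

- solid, in amounts per volume of the solution: E
- at the start none of Q is in solution
- at the start none of E is in solution
- D is what Q becomes in solution

Two people read these runs differently. The first holds to plain first order: each charge loses the same share of E in the same time. From the noon reading of 37 % G at 50.0 h, this view gives 58.8 % at 4.0 d. The second holds to zero order: the same amount of G appears per day at either charge.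

The readings favour the second. Interpolated to that noon time, the dusk run has 18.5 % G. Divide one share by the other and time drops out. The ratio of noon to dusk is 2.00, as read, and the ratio of the charges, dusk to noon, is 2.00.

My own reckoning carries one quantity. The scaled share is a run's share of G at a given time, times its charge, divided by the new charge, with Q and the time held. Dusk at 4.00 d gives 76.0 % for the noon flask. It assumes that solid still stands, so E is the reading to watch. Noon's last reading leaves 8.00 % of the charge, as read, as neither E nor G. With that same gap, E in the noon flask stands near 16.0 % at 4.0 d.

The forecast sides with the second person: “the rate is zero order in charged E”. It shades for a possible sag and gives 66 %, range 56 % to 74 %, and sat 50 %, range 12 % to 95 %. My unshaded figure lies above that range. The runs hold no reading of D.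

The noon flask gives 76.9 % G and D at 75.5 % of saturation.

Q ⇌ D, rate k1*(csat - [D]) (kL = 0.0129 /min); L + D → G (k = 0.407 /M/min); L → X (k = 9.75 × 10⁻⁵ /min); E ⇌ L, rate k4*(cs4 - [L]) while solid is left; crystals form when [L] > cs4 (solubility = 0.0690 M, k = 4.97 × 10⁻⁴ /min); L → Z (k = 2.71 × 10⁻⁶ /min) The scaled share was 0.90 percentage points lower, and for 0.80 M of E it gives 19.0 % against the simulated 19.2 %. The first view has its region past the solid, where the step L + D → G runs in proportion to what is left of L: at 40.0 d E stands at 0 % and G at 96.5 %. In the noon flask, each step taken net, D is made 1.00 times as fast as it is used up at 1.98 d, and 1.00 times at 4.00 d, a steady state. D stands at 75.5 % of saturation at 2.00 d and 75.5 % at 4.00 d.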